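The meeting opened on a ratio, target formed over homo product formed, both in substrate units, since with over-reaction product set aside the share asked for is that ratio divided by one plus itself.

| setting | elm | maple | birch | ash |
|---|---|---|---|---|
| substrate | 0.10 M | 0.10 M | 0.10 M (fed, over 0.500 min) | 0.10 M |
| partner | 1.50 equiv | 1.50 equiv | 1.50 equiv | 1.50 equiv |
| reagent | 1.20 equiv | 1.20 equiv (fed, over 0.500 min) | 1.20 equiv | 1.20 equiv |
| remark | a single well-mixed tank run continuously and read at steady state, 1.0 min in it on average | all but reagent at the start; reagent goes in evenly over 0.500 min, the run ends at 1.0 min | a stirred flask in which substrate is dosed at a steady rate over 0.500 min without added volume, worked up at 1.0 min | a closed flask charged with all of it at once and left for 1.0 min |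
| time |  | 1.0 min | 1.0 min | 1.0 min |

    2 open intermediate → homo product (k1 = 0.265 M⁻¹ s⁻¹)
    reagent + partner → second intermediate (k2 = 0.0852 M⁻¹ s⁻¹)
    open intermediate + second intermediate → target (k3 = 0.196 M⁻¹ s⁻¹)
    partner + target → over-reaction product (k4 = 0.0396 M⁻¹ s⁻¹)
    substrate + reagent → open intermediate (k5 = 0.0964 M⁻¹ s⁻¹)

- the set-up with the highest share of target in all that became target or homo product or over-reaction product, at the outlet or at the end ("none" if the first two lie within 2 percentage points) (elm / maple / birch / ash / none)
- share of target in all that became target or homo product or over-reaction product, at the outlet or at the end, elm
- share of target in all that became target or homo product or over-reaction product, at the outlet or at the end, maple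
- share of target in all that became target or homo product or over-reaction product, at the outlet or at the end, birch
- share of target in all that became target or homo product or over-reaction product, at the outlet or at the end, ash

- percent here means substrate units held: one homo product counts as two
- a doubled species enters its step squared and goes two at a time
- the stated concentrations are those of everything mixed, before any reaction; amounts are the same in each set-up
- the feed brings no volume worth counting
- run time (maple): 1.0 min

I reported my reckoning first. In ash, step 4 halves target in 1.9 min at the charged partner, longer than the 1.0 min run, so I set over-reaction product aside. Target over homo product is then the constant of step 3 times c(second intermediate), over twice the constant of step 1 times c(open intermediate).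

I argued that reagent enters the making of both intermediates and cancels, which leaves 0.0852 M⁻¹ s⁻¹ times c(partner) against 0.0964 M⁻¹ s⁻¹ times c(substrate), a ratio of 1.33 at the charge. Putting that ratio in for c(second intermediate) over c(open intermediate) gives the split number, target made per unit of homo product made as the charges stand, 0.490, and so a share of 32.9%.

I held this for ash and for maple, where dosed reagent cancels as well, and gave no figure for elm, where I had not reckoned over-reaction product. For birch, the substrate dosed so far averages 0.750 of the charge over the run, which raises the split number to 0.654 and the share to 39.5%.

The forecast's author then named birch, with elm 34.5%, maple 34%, birch 46% and ash 35%, on the ground that “dosing the substrate lets the second intermediate build up first and keeps the open intermediate low”. We agreed on the flask and parted by 6.5 percentage points on its share, the forecast being the higher.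

The simulation gives birch: elm 34.3%, maple 34.4%, birch 46.9%, ash 35.3%. At 0.500 min, birch held second intermediate at 0.0324 M beside open intermediate at 10.8%, where ash held 0.0292 M beside 18.7%. The split number of 0.490 gives 32.9% for maple, which read 34.4%, against 46.9% for birch. In the neighbour of ash charged with 3.00 equiv of reagent, reagent cancels, so the split number stays 0.490 and gives 32.9%. The computed share there is 40.4%, 7.5 points above it.

The numbers are invented; the flask was simulated.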